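The constants stand for no real mixture; what happens was integrated by code.

Start from the leftover, the L that finds no X, and watch it in the two flasks below, maple and oak.

    X + D → X.D (k1 = 370 M⁻¹ s⁻¹)
    2 L → L2 (k2 = 1.1 M⁻¹ s⁻¹)
    L + X → Z + Q (k3 = 650 M⁻¹ s⁻¹)

- maple: L 2.0 × 10⁻⁴ M; X 1.00 equiv; D 0.100 mM; time 10 min
- oak: L 2.0 × 10⁻⁴ M; X 1.00 equiv; D 0.0500 mM; time 10 min

* which of the two ends with the longer chains by the average number of monomer units in a chain (unreacted monomers counted as chains of one) ("neither" if they lie within 10 %) (maple / oak / neither)
* average number of monomer units in a chain (unreacted monomers counted as chains of one) at the end, maple
* average number of monomer units in a chain (unreacted monomers counted as chains of one) at the end, oak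

- percent here means L units held: one L2 counts as two
- for a step with 2 of a species take k times the square, and two of it per event
- each molecule carries two end groups: a chain counts once for every two ends that are left, dead ends included; the units are half of the end groups of the two monomers charged
- a link that another step uses up counts as cut, two dead ends; so do two ends of one kind that react with each other
- run time (maple): 10 min

Count the chains first. The units are half of the end groups charged, and each Z joins two chains into one, so the length is the units over the units minus the links. With X at 1.00 equiv, that is one over the fraction of L not linked; L2 and X.D are not links.

Now count half-lives at maple's charges, each by its own step alone with the other concentrations as charged. L halves by linking in 0.089 min, X halves by capping with D in 0.31 min, and L halves by the L + L step in 37.9 min, so I set that slow step aside. Linking and capping both need X, so cX cancels between them, and ln cL falls faster than ln cD by the ratio of the linking constant to the capping constant, a selectivity factor S = 1.76. The fraction of L not linked is therefore the fraction of D left, y, raised to the power S. Each X used takes one L or one D, so if the whole charge of X reacts, and X and L are charged equally, that fraction is also a times (one minus y), where a is D charged over L charged.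

Turn the settings. For D, maple has a = 0.500; guessing half and taking the S-th root twice gives y = 47.7 % and a length of 3.83. Oak has a = 0.250, which gives y = 36.9 % and a length of 6.34. Raising cL at fixed D, with X held in equivalents, lowers a, so by hand the chains lengthen. Moving X off 1.00 equiv changes both the units and the relation above, so it needs its own count. Time should do little to the length, since 10 min far exceeds the linking and capping half-lives.

The forecast says oak, with 3.7 for maple and 6 for oak, holding that “Halving D therefore leaves more X for linking”. My lengths are higher than its.

The flasks give oak, with 3.76 in maple and 6.17 in oak, and after 100 min they stand at 3.76 and 6.17. Maple's length has moved by 0.376 once X stands at 0.909 equiv or 1.09 equiv. Maple's D left, 46.9 %, raised to S gives 26.4 % against 26.6 % not linked. Take the neighbouring flask, oak with 0.250 equiv of X, where the unlinked fraction is one minus 0.250 plus a times the fraction of D used. Two passes give y = 86.1 %, Z at 21.5 % and a length of 1.52; that flask gives D 86.9 %, Z 21.7 % and length 1.53.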